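The numbers in the tables stem from a simulated flask for an exercise, and the scatter is random.

The target in the blue flask, the very flask asked about, rises and then falls in the readings, so I look for its peak inside the allowed 30 min.

| flask | solid substrate | protic impurity | remark | time |
|---|---|---|---|---|
| blue | 0.0050 M | 0.25 mM | the very flask that is asked about, followed so far |  |
| ochre | 0.0025 M | 0.25 mM | run made earlier |  |
| flask | 0.0050 M | 0.250 mM |  | 30 min |

| run | time / min | target / % | solid substrate / % |
|---|---|---|---|
| blue | 0.200 | 7 | 72 |
| blue | 0.333 | 14 | 59 |
| blue | 0.500 | 20 | 39 |
| blue | 0.833 | 29 | 10 |
| blue | 1.33 | 20 | 2 |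
| blue | 2.50 | 7 | 1 |
| ochre | 5.00 | 0 | 0 |
| ochre | 10.0 | 2 | 2 |
| ochre | 15.0 | 0 | 0 |
| ochre | 20.0 | 1 | 0 |
| ochre | 25.0 | 0 | 0 |
| ochre | 30.0 | 0 | 0 |

(scatter of a reading: 2 percentage points)

- as a solid, counted per litre of solution: solid substrate
- the numbers in the tables scatter by 2 percentage points (one standard deviation)
- what may be going on: starting material <-> target; starting material <-> isomer of the product A; target <-> isomer of the product A; starting material + protic impurity -> quenched substrate; solid substrate <-> starting material; target <-> isomer of the product B
- at the start none of the solid substrate is in solution

1. time, not beyond 30 min, at which the flask holds most target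
2. the amount of target, in percent of the solid substrate charged, at that time

One pair looks odd: the blue flask shows 29% target within a minute, yet the ochre flask, with half the solid, reads 0% at 5.00 min.

I count half-lives. Target's late blue readings, 20% at 1.33 min and 7% at 2.50 min, give 0.772 min. This is the drain half-life, the time in which target halves once the solid has stopped feeding it. From 0.833 min to 5.00 min lie 5.39 of them, and if target in the ochre flask drains at the blue pace they take even 29% down to 0.690%, so the odd pair fits.

The blue solid halves faster than target drains, in 0.170 min. If I count all solid lost as feed for target, feed meets drain when the solid reads 6.37%, so I commit to 0.943 min.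

The forecast gives 30% at 0.9 min, a little earlier than mine: "The maximum therefore comes as the feed collapses".

The flask gives 29.0% at 0.988 min, by these steps:

    starting material ⇌ target (K = 1.41, k = 0.121 /s)
    starting material ⇌ isomer of the product A (K = 115, k = 0.00505 /s)
    target ⇌ isomer of the product A (k = 0.0239 /s)
    starting material + protic impurity → quenched substrate (k = 245 /M/s)
    solid substrate ⇌ starting material, rate k5*(cs5 - [starting material]) while solid is left; crystals form when [starting material] > cs5 (solubility = 2.80 mM, k = 0.0490 /s)
    target ⇌ isomer of the product B (K = 3.02, k = 0.00727 /s)

At 0.988 min the flask holds 0% solid substrate and 27.8% starting material. From there to 3.00 min lie 2.60 drain half-lives, which take 29.0% down to 4.77%, and the flask then holds 4.47% target.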